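**Plan**

- The target is a meso cyclopentene. Ring C1 carries a tertiary hydroxyl and the exocyclic undecanoyl C=O (an α-ketol pair); C2 and C5 carry acetoxy groups cis to each other and trans to that hydroxyl.
- Retrosynthesis: the acetates are removed and C2/C5 raised to ketones. The ring bond C1–C2 is then cut by a retro 1,2-acyl shift that re-attaches this ring carbonyl carbon to the side-chain carbonyl carbon, giving a six-membered 3-decyl-3-hydroxy-1,2,4-trione.
- The trione is cut at its tertiary C–O bond (enol hydroxylation of a decyl hydroxyquinone), and the quinone at the aryl–decyl bond (1,2,4-trimethoxybenzene plus 1-bromodecane).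
- Forward: the chain is joined to the arene first, the six-membered carbocycle is carried through as the quinone, and the five-membered ring arises only in the ring contraction; no ring is made by cyclisation.
- Stereochemistry: both ring carbinols are set in one Luche reduction, hydride entering from the face of the small tertiary hydroxyl. The side-chain carbinol formed at the same time is oxidised back at the end.

Key step: step 5

Remark: the stereodescriptors of the target describe a meso compound (mirror plane through C1 and the midpoint of C3=C4), so only relative configuration has to be controlled and all chiral intermediates are racemic.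

**Route**

Step 1
Reactants: 1 1,2,4-trimethoxybenzene; 2 1-bromodecane
Product: 4 3-decyl-1,2,4-trimethoxybenzene, via (2,3,6-trimethoxyphenyl)lithium 3 (not isolated)
Conditions: n-BuLi, TMEDA, THF, 0 °C; then 2, 0 °C to rt
Reagents that add atoms: none
Why: Directed ortho-metalation followed by SN2 alkylation: the ring position flanked by two methoxy groups is the most acidic and best chelated site, so lithiation should occur there, and the aryllithium displaces bromide from the primary halide.

Step 2
Reactants: 4 3-decyl-1,2,4-trimethoxybenzene
Product: 5 2-decyl-3-methoxycyclohexa-2,5-diene-1,4-dione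
Conditions: (NH4)2Ce(NO3)6, MeCN/H2O, 0 °C
Reagents that add atoms: water, O
Why: Oxidative demethylation of a para-dimethoxyarene by tetravalent cerium: electron transfer and capture of water at the two para-related methoxy carbons should give the para-quinone and leave the third methoxy group as a vinylogous ester.

Step 3
Reactants: 5 2-decyl-3-methoxycyclohexa-2,5-diene-1,4-dione
Product: 6 2-decyl-3-hydroxycyclohexa-2,5-diene-1,4-dione
Conditions: 70% aq. HClO4, 1,4-dioxane, rt
Reagents that add atoms: water, O
Why: Acid hydrolysis of a vinylogous methyl ester by addition–elimination of water at the methoxy-bearing carbon should give the hydroxyquinone, and acid avoids the attack on the unsubstituted quinone positions that strong base could cause.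

Step 4
Reactants: 6 2-decyl-3-hydroxycyclohexa-2,5-diene-1,4-dione
Product: 7 (±)-3-decyl-3-hydroxycyclohex-5-ene-1,2,4-trione
Conditions: dimethyldioxirane (acetone solution dried over 4 Å MS), CH2Cl2, −40 to 0 °C; evaporation, toluene azeotrope
Reagents that add atoms: dimethyldioxirane, CC1(C)OO1
Why: Electrophilic enol hydroxylation of a 2-substituted cyclic 1,3-dicarbonyl with a dioxirane (the free-enol counterpart of the Rubottom oxidation): oxygen should go to the electron-rich, decyl-bearing enol carbon rather than the electron-poor enedione alkene, acetone is the only co-product so the trione is obtained water-free, and the new stereocentre is racemic and needs no control.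

Step 5
Reactants: 7 (±)-3-decyl-3-hydroxycyclohex-5-ene-1,2,4-trione
Product: 8 2-hydroxy-2-undecanoylcyclopent-4-ene-1,3-dione
Conditions: Mg(ClO4)2 (0.2 equiv), 4 Å MS, dry MeCN, rt to 40 °C
Reagents that add atoms: none
Why: Proposed new method: chelation of divalent magnesium by the C3 hydroxyl and the C2 carbonyl of 7 polarises C2 and acidifies the O–H, and a suprafacial 1,2-shift of the C4 acyl carbon from C3 to C2 then forms the C2–C4 bond as C3–C4 breaks and C3 becomes the side-chain ketone (acyloin, or α-ketol, rearrangement). The closest known reaction type is the α-ketol ring contraction of 2-alkyl-2-hydroxycyclohexane-1,3-diones to 2-acyl-2-hydroxycyclopentanones, the manifold of the magnesium-promoted isomerisation of hop α-acids; new here is its use on a quinone-derived ene-trione. The five-membered ring is closed by migration of a ring carbon through a bridged three-centre transition state (ring contraction), not by cyclisation of an open chain. No stereocentre is formed: the stereocentre of 7 is lost and 8 is mirror-symmetric. The selectivity needed is that the C4 acyl carbon shifts to C2, and not C2 to C4 or the decyl group to either carbonyl; C2 is the inner carbon of a vicinal dione and the most electrophilic terminus, acyl carbons migrate more readily than primary alkyl groups in this manifold, and because the shifts are reversible the mixture should drain to 8, the only isomer free of a vicinal dicarbonyl. Water and base are excluded (sieves, aprotic solvent) to shut off the benzilic acid pathway open to such triones.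

Step 6
Reactants: 8 2-hydroxy-2-undecanoylcyclopent-4-ene-1,3-dione
Product: 9 2-(1-hydroxyundecyl)cyclopent-4-ene-1,2,3-triol (1-OH and 3-OH cis to each other and to the hydroxyundecyl group; trans to the 2-OH; racemic)
Conditions: NaBH4 (excess), CeCl3·7H2O, MeOH, −78 to 0 °C
Reagents that add atoms: none
Why: Luche reduction (1,2-selective borohydride reduction of enones in the presence of CeCl3): hydride should add to each ring carbonyl from the face of the small tertiary hydroxyl, anti to the larger acyl (later hydroxyalkyl) group, which sets both ring carbinols cis to each other and trans to the tertiary hydroxyl, while the side-chain ketone is reduced to a carbinol whose configuration is irrelevant.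

Step 7
Reactants: 9 2-(1-hydroxyundecyl)cyclopent-4-ene-1,2,3-triol
Product: 10 4-decyl-2,2-dimethyl-1,3-dioxaspiro[4.4]non-7-ene-6,9-diol (6-OH and 9-OH cis to each other; on the side of C4 and opposite to O1; racemic)
Conditions: 2,2-dimethoxypropane, PPTS (cat.), acetone, rt
Reagents that add atoms: 2,2-dimethoxypropane, COC(C)(C)OC
Why: Acid-catalysed transacetalisation under thermodynamic control: the tertiary hydroxyl is trans to both ring hydroxyls and can only be bridged to the side-chain hydroxyl, and a 2,2-dimethyl-1,3-dioxolane on a 1,2-diol is favoured over the six-membered acetonides open to the 1,3-diols; no stereocentre is touched.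

Step 8
Reactants: 10 4-decyl-2,2-dimethyl-1,3-dioxaspiro[4.4]non-7-ene-6,9-diol
Product: 11 4-decyl-2,2-dimethyl-1,3-dioxaspiro[4.4]non-7-ene-6,9-diyl diacetate (same relative configuration as 10)
Conditions: Ac2O, pyridine, DMAP (cat.), CH2Cl2, 0 °C to rt
Reagents that add atoms: acetic anhydride, CC(=O)OC(C)=O
Why: DMAP-catalysed esterification of the two secondary allylic hydroxyls, the only free hydroxyls left, with retention because no C–O bond of the ring is broken.

Step 9
Reactants: 11 4-decyl-2,2-dimethyl-1,3-dioxaspiro[4.4]non-7-ene-6,9-diyl diacetate
Product: 12 2-hydroxy-2-(1-hydroxyundecyl)cyclopent-4-ene-1,3-diyl diacetate (acetoxy groups cis to each other and to the side chain; trans to the ring hydroxyl; racemic)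
Conditions: AcOH/H2O (4:1), 40 °C
Reagents that add atoms: none
Why: Acid-catalysed hydrolysis of an isopropylidene acetal in aqueous acetic acid, conditions under which secondary acetates are stable and acyl migration is slow.

Step 10
Reactants: 12 2-hydroxy-2-(1-hydroxyundecyl)cyclopent-4-ene-1,3-diyl diacetate
Product: 13 (1R,2r,3S)-2-hydroxy-2-undecanoylcyclopent-4-ene-1,3-diyl diacetate (meso; acetoxy groups cis to each other and to the acyl group; trans to the hydroxyl)
Conditions: IBX, DMSO, rt
Reagents that add atoms: none
Why: IBX oxidation of the secondary alcohol of a 1,2-diol should give the α-hydroxy ketone without glycol cleavage and leave the tertiary hydroxyl and the esters untouched; removing the side-chain stereocentre restores the mirror plane, so the racemic precursor converges on the single meso target.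

**Compound list**

1 | 1,2,4-trimethoxybenzene | COc1ccc(OC)c(OC)c1 | starting material
2 | 1-bromodecane | CCCCCCCCCCBr | starting material
3 | (2,3,6-trimethoxyphenyl)lithium (formed in the flask, not isolated) | [Li]c1c(OC)ccc(OC)c1OC | intermediate
4 | 3-decyl-1,2,4-trimethoxybenzene | CCCCCCCCCCc1c(OC)ccc(OC)c1OC | intermediate
5 | 2-decyl-3-methoxycyclohexa-2,5-diene-1,4-dione | CCCCCCCCCCC1=C(OC)C(=O)C=CC1=O | intermediate
6 | 2-decyl-3-hydroxycyclohexa-2,5-diene-1,4-dione | CCCCCCCCCCC1=C(O)C(=O)C=CC1=O | intermediate
7 | (±)-3-decyl-3-hydroxycyclohex-5-ene-1,2,4-trione (racemic, one enantiomer drawn) | CCCCCCCCCC[C@]1(O)C(=O)C(=O)C=CC1=O | intermediate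
8 | 2-hydroxy-2-undecanoylcyclopent-4-ene-1,3-dione (achiral) | CCCCCCCCCCC(=O)C1(O)C(=O)C=CC1=O | intermediate
9 | 2-(1-hydroxyundecyl)cyclopent-4-ene-1,2,3-triol, 1-OH and 3-OH cis to each other and to the side chain, trans to 2-OH (racemic, one enantiomer drawn) | CCCCCCCCCC[C@H](O)[C@@]1(O)[C@@H](O)C=C[C@H]1O | intermediate
10 | 4-decyl-2,2-dimethyl-1,3-dioxaspiro[4.4]non-7-ene-6,9-diol, hydroxyls cis to each other, on the side of C4 (racemic, one enantiomer drawn) | CCCCCCCCCC[C@@H]1OC(C)(C)O[C@@]12[C@@H](O)C=C[C@H]2O | intermediate
11 | 4-decyl-2,2-dimethyl-1,3-dioxaspiro[4.4]non-7-ene-6,9-diyl diacetate, same relative configuration (racemic, one enantiomer drawn) | CCCCCCCCCC[C@@H]1OC(C)(C)O[C@@]12[C@@H](OC(C)=O)C=C[C@H]2OC(C)=O | intermediate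
12 | 2-hydroxy-2-(1-hydroxyundecyl)cyclopent-4-ene-1,3-diyl diacetate, acetoxy groups cis to each other and to the side chain (racemic, one enantiomer drawn) | CCCCCCCCCC[C@H](O)[C@@]1(O)[C@@H](OC(C)=O)C=C[C@H]1OC(C)=O | intermediate
13 | (1R,2r,3S)-2-hydroxy-2-undecanoylcyclopent-4-ene-1,3-diyl diacetate (meso) | CCCCCCCCCCC(=O)[C@@]1(O)[C@@H](OC(C)=O)C=C[C@H]1OC(C)=O | target

**Totals**

Total step count: 10. Longest linear sequence: 10 steps (from 1; 2 enters in step 1).

**Steps most likely to fail**

Step 5 (the proposed new method). The acyl shift may not be selected: C2 may migrate to the enone carbonyl or the decyl group may shift, the ketol equilibrium may lie on the wrong side, or traces of water may divert the trione into hydrate formation and benzilic acid-type contraction. The fallback uses known chemistry, sets out from 2 and comes back to the route at 8; it builds the five-membered ring by condensation instead of contraction.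
- Mg turnings in THF convert 2 into decylmagnesium bromide F1.
- Acylation of F1 with 2-chloro-N-methoxy-N-methylacetamide (Weinreb ketone synthesis) gives 1-chlorododecan-2-one F2.
- PPh3 in toluene gives (2-oxododecyl)triphenylphosphonium chloride F3, and aqueous NaOH the stabilised ylide 1-(triphenylphosphoranylidene)dodecan-2-one F4.
- Wittig olefination of maleic anhydride with F4 gives the ylidenebutenolide (E)-5-(2-oxododecylidene)furan-2(5H)-one F5; either alkene isomer serves.
- NaOMe in MeOH opens the enol lactone and recloses it by Claisen condensation (ylidenebutenolide rearrangement) to 2-undecanoylcyclopent-4-ene-1,3-dione F6.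
- Dimethyldioxirane hydroxylates the central carbon of this enolised triketone to give 8.

Step 4. Oxygen transfer to the hydrogen-bonded, acidic enol may be sluggish, so that one-electron oxidation and over-oxidation compete, and the electrophilic trione may hydrate on concentration. The fallback sets out from 5 and comes back at 7, bypassing 6 and the free enol.
- Dimethyldioxirane epoxidises the enol-ether double bond of 5 to 1-decyl-6-methoxy-7-oxabicyclo[4.1.0]hept-3-ene-2,5-dione F7, a neutral, isolable precursor.
- PPTS in CH2Cl2 containing one equivalent of water opens the α-methoxy epoxide through its oxocarbenium ion, and the hemiketal loses methanol to give 7, which is dried over sieves before step 5.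

Step 6. Facial selectivity of hydride addition may be poor, giving ring-carbinol epimers, because both faces of the ring carbonyls carry a substituent of the same quaternary carbon. The fallback sets out from 9 as obtained (the stereoisomer mixture) and comes back at 10, so step 7 is also skipped.
- MnO2 in CH2Cl2 re-oxidises only the allylic ring carbinols of all stereoisomers, which converge on 2-hydroxy-2-(1-hydroxyundecyl)cyclopent-4-ene-1,3-dione F8.
- 2,2-Dimethoxypropane and PPTS close its only two hydroxyls to 4-decyl-2,2-dimethyl-1,3-dioxaspiro[4.4]non-7-ene-6,9-dione F9, with no regiochemical choice.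
- Luche reduction of F9, in which one face is shielded by the dioxolane carbon bearing the decyl chain and the other carries only the ring oxygen, should give 10.

**Further compounds**

F1 | step 5 | decylmagnesium bromide | CCCCCCCCCC[Mg]Br
F2 | step 5 | 1-chlorododecan-2-one | CCCCCCCCCCC(=O)CCl
F3 | step 5 | (2-oxododecyl)triphenylphosphonium chloride | CCCCCCCCCCC(=O)C[P+](c1ccccc1)(c1ccccc1)c1ccccc1.[Cl-]
F4 | step 5 | 1-(triphenylphosphoranylidene)dodecan-2-one | CCCCCCCCCCC(=O)C=P(c1ccccc1)(c1ccccc1)c1ccccc1
F5 | step 5 | (E)-5-(2-oxododecylidene)furan-2(5H)-one | CCCCCCCCCCC(=O)/C=C1\C=CC(=O)O1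
F6 | step 5 | 2-undecanoylcyclopent-4-ene-1,3-dione | CCCCCCCCCCC(=O)C1C(=O)C=CC1=O
F7 | step 4 | 1-decyl-6-methoxy-7-oxabicyclo[4.1.0]hept-3-ene-2,5-dione (racemic, one enantiomer drawn) | CCCCCCCCCC[C@]12O[C@@]1(OC)C(=O)C=CC2=O
F8 | step 6 | 2-hydroxy-2-(1-hydroxyundecyl)cyclopent-4-ene-1,3-dione (racemic, one enantiomer drawn) | CCCCCCCCCC[C@H](O)C1(O)C(=O)C=CC1=O
F9 | step 6 | 4-decyl-2,2-dimethyl-1,3-dioxaspiro[4.4]non-7-ene-6,9-dione (racemic, one enantiomer drawn) | CCCCCCCCCC[C@@H]1OC(C)(C)OC12C(=O)C=CC2=O
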